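**Retrosynthetic overview**
1. Target 16 ⇐ hydroxy lactone 14 + (R)-2-methylbutanoic acid (esterification, last step).
2. 14 ⇐ α-hydroxy aldehyde 12: the C6–C7 bond and the lactone C–O bond form in one operation by chelation-controlled intramolecular Hosomi–Sakurai allylation/lactonisation. This closes the second seven-membered ring (the ten-membered carbocycle) and the γ-lactone together.
3. 12 ⇐ allyl oxepane diol 9: cross-metathesis with ethyl 2-(trimethylsilylmethyl)acrylate, then primary-selective oxidation.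
4. 9 ⇐ diene diol 7: Sharpless epoxidation, then 7-exo epoxide opening at C4 by the C9 hydroxyl (oxepane, first ring).
5. 7 ⇐ geranyl acetate: C8 allylic oxidation, Ru-BINAP hydrogenation (sets C10), Brown allylation (sets C9).

Assumption: germacrane numbering is used (C4(Me)–O–C9 ether, C5 ester, C6–O/C12 lactone, C7 ring fusion, C10 CHMe, C11=C13; geraniol C1…C8 become C6, C5, C4, C3, C2, C1, C10, C9), and (R)-2-methylbutanoic acid (R as read from the SMILES), (+)-Ipc2B(allyl) and ethyl 2-(trimethylsilylmethyl)acrylate are taken as catalogue chemicals.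

**Step 1**
Reactants: 1 geranyl acetate
Product: 2 (2E,6E)-8-hydroxy-3,7-dimethylocta-2,6-dien-1-yl acetate
Conditions: SeO2 (cat.), t-BuOOH, salicylic acid (cat.), CH2Cl2, 23 °C
Reagents that add atoms: selenium dioxide O=[Se]=O (catalytic oxygen-transfer agent); tert-butyl hydroperoxide CC(C)(C)OO (terminal oxidant)
Why: Sharpless SeO2/t-BuOOH allylic oxidation (ene reaction then [2,3]-sigmatropic shift) hydroxylates the (E)-methyl of the electron-richer 6,7-olefin, while the 2,3-olefin is deactivated by the allylic acetate.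

**Step 2**
Reactants: 2 (2E,6E)-8-hydroxy-3,7-dimethylocta-2,6-dien-1-yl acetate
Product: 3 (2E,7S)-8-hydroxy-3,7-dimethyloct-2-en-1-yl acetate
Conditions: Ru(OAc)2[(S)-BINAP] (1 mol%), H2 (100 atm), MeOH, 23 °C
Reagents that add atoms: none
Why: Noyori asymmetric hydrogenation of an allylic alcohol, in which the Ru-bound alkoxide directs H2 to one olefin face (same facial sense as geraniol → (R)-citronellol with (S)-BINAP) and sets the future C10 as S, while the hydroxyl-free 2,3-olefin is not reduced.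

**Step 3**
Reactants: 3 (2E,7S)-8-hydroxy-3,7-dimethyloct-2-en-1-yl acetate
Product: 4 (2E,7S)-3,7-dimethyl-8-oxooct-2-en-1-yl acetate
Conditions: TEMPO (cat.), PhI(OAc)2, CH2Cl2, 0 → 23 °C; used crude
Reagents that add atoms: none
Why: TEMPO/PhI(OAc)2 (oxoammonium) oxidation of the primary alcohol is non-basic, so the α-methyl stereocentre is not epimerised.

**Step 4**
Reactants: 4 (2E,7S)-3,7-dimethyl-8-oxooct-2-en-1-yl acetate; 5 (+)-B-allyldiisopinocampheylborane
Product: 7 (2E,7S,8R)-3,7-dimethylundeca-2,10-diene-1,8-diol, via borinate ester 6 (not isolated)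
Conditions: 5, Et2O, −78 °C; then 3 M NaOH, 30% H2O2, MeOH, 0 → 23 °C
Reagents that add atoms: (+)-B-allyldiisopinocampheylborane C=CCB([C@H]1C[C@H]2C[C@@H]([C@@H]1C)C2(C)C)[C@H]1C[C@H]2C[C@@H]([C@@H]1C)C2(C)C
Why: Brown asymmetric allylboration through a chair Zimmerman–Traxler transition state adds allyl to the Re face under reagent control and sets the carbinol (future C9) as R, anti to the methyl; the alkaline peroxide work-up that cleaves the borinate also saponifies the acetate.

**Step 5**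
Reactants: 7 (2E,7S,8R)-3,7-dimethylundeca-2,10-diene-1,8-diol
Product: 9 (1S)-1-[(2R,6S,7R)-2,6-dimethyl-7-(prop-2-en-1-yl)oxepan-2-yl]ethane-1,2-diol, via epoxy alcohol 8 (not isolated)
Conditions: Ti(OiPr)4 (0.3 equiv), L-(+)-DET (0.36 equiv), t-BuOOH, 4 Å MS, CH2Cl2, −20 °C; then CSA (0.3 equiv), −20 → 23 °C
Reagents that add atoms: tert-butyl hydroperoxide CC(C)(C)OO
Why: Katsuki–Sharpless asymmetric epoxidation with L-(+)-DET gives the (2S,3S)-epoxy alcohol (sets C5 and C4), and acid then triggers a 7-exo-tet opening by the C9 hydroxyl at the tertiary epoxide carbon with inversion, so C4 becomes R, C5–OH keeps its configuration and the C4–O–C9 oxepane is closed.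

**Step 6**
Reactants: 9 (1S)-1-[(2R,6S,7R)-2,6-dimethyl-7-(prop-2-en-1-yl)oxepan-2-yl]ethane-1,2-diol; 10 ethyl 2-[(trimethylsilyl)methyl]prop-2-enoate
Product: 11 ethyl (2Z)-4-{(2R,3S,7R)-7-[(1S)-1,2-dihydroxyethyl]-3,7-dimethyloxepan-2-yl}-2-[(trimethylsilyl)methyl]but-2-enoate (E/Z mixture, Z major, used as such)
Conditions: 10 (5 equiv), Hoveyda–Grubbs II (10 mol%), CH2Cl2, 40 °C
Reagents that add atoms: ethyl 2-[(trimethylsilyl)methyl]prop-2-enoate C=C(C[Si](C)(C)C)C(=O)OCC
Why: Olefin cross-metathesis between a terminal alkene and a non-dimerising 1,1-disubstituted acrylate used in excess gives the trisubstituted 2-(silylmethyl)enoate, whose E/Z ratio does not matter for the open-transition-state C–C bond formation that follows.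

**Step 7**
Reactants: 11 ethyl (2Z)-4-{(2R,3S,7R)-7-[(1S)-1,2-dihydroxyethyl]-3,7-dimethyloxepan-2-yl}-2-[(trimethylsilyl)methyl]but-2-enoate
Product: 12 ethyl (2Z)-4-{(2R,3S,7R)-7-[(1R)-1-hydroxy-2-oxoethyl]-3,7-dimethyloxepan-2-yl}-2-[(trimethylsilyl)methyl]but-2-enoate
Conditions: TEMPO (0.1 equiv), PhI(OAc)2 (1.1 equiv), CH2Cl2, 0 °C; used crude at once
Reagents that add atoms: none
Why: Oxoammonium (TEMPO) oxidation is selective for the primary over the hindered secondary hydroxyl and gives the α-hydroxy aldehyde, which is carried on immediately to avoid dimerisation or epimerisation at C5 (the descriptor changes from S to R only through CIP priorities).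

**Step 8**
Reactants: 12 ethyl (2Z)-4-{(2R,3S,7R)-7-[(1R)-1-hydroxy-2-oxoethyl]-3,7-dimethyloxepan-2-yl}-2-[(trimethylsilyl)methyl]but-2-enoate
Product: 14 (4R,5S,6R,7R,9R,10S)-5-hydroxy-4,9-epoxygermacr-11(13)-en-12,6-olide (the target without its acyl group), via hydroxy ester 13 (not isolated)
Conditions: TiCl4 (2.2 equiv), 2,6-di-tert-butyl-4-methylpyridine, CH2Cl2, −78 → 23 °C; aq. NaHCO3
Reagents that add atoms: none
Why: Intramolecular Hosomi–Sakurai allylation of a 2-(silylmethyl)enoate followed by lactonisation: the C5 titanium alkoxide chelates the aldehyde (Cram-chelate addition, 5,6-syn, C6 = R), the tethered allylsilane adds through an antiperiplanar open transition state with the ester-bearing allyl unit exo to the C1–C3 bridge (H-6/H-7 trans, C7 = R), and the γ-hydroxy ester then closes to the trans-fused α-methylene lactone, so the C6–C7 ring bond and the lactone form in one operation.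

**Step 9**
Reactants: 14 (4R,5S,6R,7R,9R,10S)-5-hydroxy-4,9-epoxygermacr-11(13)-en-12,6-olide; 15 (R)-2-methylbutanoic acid
Product: 16 (4R,5S,6R,7R,9R,10S)-5-[(2R)-2-methylbutanoyloxy]-4,9-epoxygermacr-11(13)-en-12,6-olide (target)
Conditions: 15, DIC, DMAP (0.3 equiv), CH2Cl2, 23 °C
Reagents that add atoms: (R)-2-methylbutanoic acid CC[C@@H](C)C(=O)O
Why: Steglich esterification acylates the hindered C5 hydroxyl without touching any ring stereocentre, and the mild carbodiimide/DMAP conditions keep the α-stereocentre of the acid.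

**Compound list**
1 | geranyl acetate, (2E)-3,7-dimethylocta-2,6-dien-1-yl acetate | CC(C)=CCC/C(C)=C/COC(C)=O | starting material
2 | (2E,6E)-8-hydroxy-3,7-dimethylocta-2,6-dien-1-yl acetate | CC(=O)OC/C=C(\C)CC/C=C(\C)CO | intermediate
3 | (2E,7S)-8-hydroxy-3,7-dimethyloct-2-en-1-yl acetate | CC(=O)OC/C=C(\C)CCC[C@H](C)CO | intermediate
4 | (2E,7S)-3,7-dimethyl-8-oxooct-2-en-1-yl acetate | CC(=O)OC/C=C(\C)CCC[C@H](C)C=O | intermediate
5 | (+)-B-allyldiisopinocampheylborane (from (−)-α-pinene) | C=CCB([C@H]1C[C@H]2C[C@@H]([C@@H]1C)C2(C)C)[C@H]1C[C@H]2C[C@@H]([C@@H]1C)C2(C)C | starting material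
6 | (2E,7S,8R)-8-{[bis(isopinocampheyl)boranyl]oxy}-3,7-dimethylundeca-2,10-dien-1-yl acetate | CC(=O)OC/C=C(\C)CCC[C@H](C)[C@@H](CC=C)OB([C@H]1C[C@H]2C[C@@H]([C@@H]1C)C2(C)C)[C@H]1C[C@H]2C[C@@H]([C@@H]1C)C2(C)C | intermediate
7 | (2E,7S,8R)-3,7-dimethylundeca-2,10-diene-1,8-diol | OC/C=C(\C)CCC[C@H](C)[C@H](O)CC=C | intermediate
8 | {(2S,3S)-3-[(4S,5R)-5-hydroxy-4-methyloct-7-en-1-yl]-3-methyloxiran-2-yl}methanol | OC[C@@H]1O[C@@]1(C)CCC[C@H](C)[C@H](O)CC=C | intermediate
9 | (1S)-1-[(2R,6S,7R)-2,6-dimethyl-7-(prop-2-en-1-yl)oxepan-2-yl]ethane-1,2-diol | C=CC[C@H]1O[C@](C)(CCC[C@@H]1C)[C@@H](O)CO | intermediate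
10 | ethyl 2-[(trimethylsilyl)methyl]prop-2-enoate | C=C(C[Si](C)(C)C)C(=O)OCC | starting material
11 | ethyl (2Z)-4-{(2R,3S,7R)-7-[(1S)-1,2-dihydroxyethyl]-3,7-dimethyloxepan-2-yl}-2-[(trimethylsilyl)methyl]but-2-enoate | CCOC(=O)/C(C[Si](C)(C)C)=C/C[C@H]1O[C@](C)(CCC[C@@H]1C)[C@@H](O)CO | intermediate
12 | ethyl (2Z)-4-{(2R,3S,7R)-7-[(1R)-1-hydroxy-2-oxoethyl]-3,7-dimethyloxepan-2-yl}-2-[(trimethylsilyl)methyl]but-2-enoate | CCOC(=O)/C(C[Si](C)(C)C)=C/C[C@H]1O[C@](C)(CCC[C@@H]1C)[C@@H](O)C=O | intermediate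
13 | ethyl 2-[(1R,2S,3R,4R,6R,7S)-2,3-dihydroxy-1,7-dimethyl-11-oxabicyclo[4.4.1]undecan-4-yl]prop-2-enoate | C=C(C(=O)OCC)[C@H]1C[C@H]2O[C@](C)(CCC[C@@H]2C)[C@@H](O)[C@@H]1O | intermediate
14 | (4R,5S,6R,7R,9R,10S)-5-hydroxy-4,9-epoxygermacr-11(13)-en-12,6-olide | C=C1C(=O)O[C@@H]2[C@@H]1C[C@H]1O[C@](C)(CCC[C@@H]1C)[C@H]2O | intermediate
15 | (R)-2-methylbutanoic acid | CC[C@@H](C)C(=O)O | starting material
16 | (4R,5S,6R,7R,9R,10S)-5-[(2R)-2-methylbutanoyloxy]-4,9-epoxygermacr-11(13)-en-12,6-olide (CNP0136059.1) | C=C1C(=O)O[C@@H]2[C@@H]1C[C@H]1O[C@](C)(CCC[C@@H]1C)[C@H]2OC(=O)[C@H](C)CC | target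

**Step count:** 9 steps in total; longest linear sequence 9 steps (from geranyl acetate).

**Steps most likely to fail**

Step 8 (ring closure and lactonisation). The ester-deactivated allylsilane may protodesilylate before it adds, and the ring fusion (trans versus cis) or the C6 configuration could come out wrong, because both rest on a transition-state argument, not on a stereospecific event. The fallback sets out from 9 and changes the nucleophile to a metal-templated allyl species. Cross-metathesis of 9 with methyl 2-(bromomethyl)acrylate gives methyl (2Z)-2-(bromomethyl)-4-{(2R,3S,7R)-7-[(1S)-1,2-dihydroxyethyl]-3,7-dimethyloxepan-2-yl}but-2-enoate F1. TEMPO/PhI(OAc)2 oxidation gives methyl (2Z)-2-(bromomethyl)-4-{(2R,3S,7R)-7-[(1R)-1-hydroxy-2-oxoethyl]-3,7-dimethyloxepan-2-yl}but-2-enoate F2. CrCl2 in THF then effects an intramolecular Nozaki–Hiyama–Kishi allylation through an E/Z-equilibrating allylchromium in a closed chair transition state, and the hydroxy ester lactonises spontaneously. The fallback comes back to the route at 14; the ring fusion from this closed transition state must be checked, since 2-alkoxycarbonyl allylmetals often favour the cis lactone.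

Step 6 (cross-metathesis). The 1,1-disubstituted, neopentyl-like acrylate 10 may be too hindered to turn over. The fallback sets out from 9 and replaces metathesis by olefination. Ozonolysis (O3, then Me2S) gives {(2R,3S,7R)-7-[(1S)-1,2-dihydroxyethyl]-3,7-dimethyloxepan-2-yl}acetaldehyde F3. Horner–Wadsworth–Emmons reaction with ethyl 2-(diethoxyphosphoryl)-3-(trimethylsilyl)propanoate (NaH, THF) gives the same 2-(silylmethyl)enoate as an E/Z mixture. The fallback comes back at 11.

Step 7 (oxidation of the 1,2-diol to the α-hydroxy aldehyde). Glycol cleavage, over-oxidation, or dimerisation and α-ketol isomerisation of 12 are all possible. The fallback sets out from 8, here isolated after the epoxidation with no acid added, and oxidises before the diol exists. Cross-metathesis of 8 with 10 gives ethyl (2Z,5R,6S)-5-hydroxy-9-[(2S,3S)-3-(hydroxymethyl)-2-methyloxiran-2-yl]-6-methyl-2-[(trimethylsilyl)methyl]non-2-enoate F4. TEMPO/PhI(OAc)2 now meets only one primary alcohol and gives ethyl (2Z,5R,6S)-9-[(2S,3R)-3-formyl-2-methyloxiran-2-yl]-5-hydroxy-6-methyl-2-[(trimethylsilyl)methyl]non-2-enoate F5. A Lewis acid (BF3·OEt2, then TiCl4, CH2Cl2, −78 °C) opens the epoxide through the secondary hydroxyl (7-exo) and then drives the allylsilane addition and lactonisation in the same flask, forming all three rings at once. The fallback comes back at 14; its own risk is Lewis-acid rearrangement (formyl shift) of the epoxy aldehyde.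

**Further compounds**
F1 | step 8 | methyl (2Z)-2-(bromomethyl)-4-{(2R,3S,7R)-7-[(1S)-1,2-dihydroxyethyl]-3,7-dimethyloxepan-2-yl}but-2-enoate | COC(=O)/C(CBr)=C/C[C@H]1O[C@](C)(CCC[C@@H]1C)[C@@H](O)CO
F2 | step 8 | methyl (2Z)-2-(bromomethyl)-4-{(2R,3S,7R)-7-[(1R)-1-hydroxy-2-oxoethyl]-3,7-dimethyloxepan-2-yl}but-2-enoate | COC(=O)/C(CBr)=C/C[C@H]1O[C@](C)(CCC[C@@H]1C)[C@@H](O)C=O
F3 | step 6 | {(2R,3S,7R)-7-[(1S)-1,2-dihydroxyethyl]-3,7-dimethyloxepan-2-yl}acetaldehyde | O=CC[C@H]1O[C@](C)(CCC[C@@H]1C)[C@@H](O)CO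
F4 | step 7 | ethyl (2Z,5R,6S)-5-hydroxy-9-[(2S,3S)-3-(hydroxymethyl)-2-methyloxiran-2-yl]-6-methyl-2-[(trimethylsilyl)methyl]non-2-enoate | CCOC(=O)/C(C[Si](C)(C)C)=C/C[C@@H](O)[C@@H](C)CCC[C@]1(C)O[C@H]1CO
F5 | step 7 | ethyl (2Z,5R,6S)-9-[(2S,3R)-3-formyl-2-methyloxiran-2-yl]-5-hydroxy-6-methyl-2-[(trimethylsilyl)methyl]non-2-enoate | CCOC(=O)/C(C[Si](C)(C)C)=C/C[C@@H](O)[C@@H](C)CCC[C@]1(C)O[C@H]1C=O
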